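## Structural features

Target 14 is a (2S)-flavanone. Benzo ring A is fused to the dihydropyran-4-one ring C (O1, C2, C3, C4, C4a, C8a), and catechol ring B (C1′–C6′, hydroxyls on C3′ and C4′) is attached at C2. C2 is the only stereocentre; it is benzylic, bears O1 and lies β to the C4 carbonyl, so base can open ring C by retro-oxa-Michael reaction to the achiral 2′-hydroxychalcone and erase it, the more easily because there is no 5-OH. Ring A carries a free 7-OH and, at C8 between C7–OH and C8a–O1, the chain C1″H2–C2″H=C3″(CH3)–C4″H2OH with a Z double bond, i.e. C4″ is cis to C1″. This is the less accessible geometry, since allylic oxidation of a prenyl group and stabilised-ylide olefinations both favour the E alcohol. Fragile groups are the catechol (oxidation in base), the primary allylic alcohol held next to a phenol (ionisation and cyclisation onto O7 under acid), the trisubstituted alkene (no hydrogenolysis) and the enolisable ketone. The real difficulty is to place the complete Z chain on the crowded C8 without E/Z leakage and without conditions that damage C2; the configuration at C2 is the second problem. The key step exploits the unit O7–C7–C8–C1″, which is a latent ortho-quinone methide (O7=C7–C8=C1″H2) with C1″ as the electrophilic terminus. It also exploits the cis relation of the C4″ oxygen to C2″, which can be stored in a five-membered ring O–C4″–C3″=C2″–B.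

## Logic of the disconnections

**14 to 13.** The four O–Si bonds at O7, O3′, O4′ and O4″ are cut. Silyl ethers are chosen because fluoride removes them near neutrality, whereas hydrogenolysis (alkene), strong acid (allylic alcohol beside the phenol) and strong base (C2) are all excluded. The gain is only protection. The forward step must use buffered fluoride with exclusion of air.

**13 to 8 and 12.** The C2–C1′ bond is cut. This removes the only stereocentre, returns ring C to a flat pyranone and splits the molecule into two halves of similar size, with no chalcone on the pathway. The forward step must add the aryl group of 12 to C2 of 8 on one face, end by protonation and not by β-hydride elimination, and tolerate silyl ethers and the trisubstituted alkene.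

**8 to 7.** The O–Si bonds at O7 and O4″ are cut. They are there because a free phenol next to an allylic alcohol would be exposed to cationic divalent palladium in the arylation. The forward step is a plain double silylation.

**7 to 5 and 3 (key).** The C1″–C2″ bond is cut. C1″ becomes the exocyclic carbon of ortho-quinone methide 6, released from 5, and C2″ becomes the boron-bearing alkenyl carbon of 3, in which boron and the C4″ oxygen share a five-membered ring. The whole side chain, its Z geometry and its free hydroxyl then arrive in one step with no redox change. The forward step must release 6 under conditions that the C–B bond survives, and must transfer the alkenyl group from boron to C1″ faster than 6 oligomerises or the pyranone is attacked.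

**5 to 4.** The C8–C1″ bond is cut (ortho-aminomethylation). The 7-OH directs the one-carbon electrophile to C8, the ortho position between the two oxygens. The forward step must stop at mono-substitution at C8 and leave C6 and the pyranone alone.

**3 to 1, through 2.** The C3″–CH3 bond and the C2″–B bond are cut; both groups are added across the triple bond of 1. Alkoxide-directed anti addition puts the metal cis to the CH2O group in the cyclic intermediate 2, which is exactly the Z relation needed. The forward step must be regioselective and anti, and the exchange of magnesium for boron must occur with retention.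

**12 to 10 (through 11), and 10 to 9.** The C–B bond is cut back to the aryl bromide through aryllithium 11, and the two O–Si bonds back to the diol 9. These are standard operations with no selectivity issue beyond keeping the metal away from a silyloxy-bearing ortho position.

## Other disconnections considered

Alternative 1: The first idea is to cut O1–C2 and C2′... that is, to open ring C to the chalcone A1 and to form A1 by Claisen–Schmidt condensation; the forward key step would be a 6-endo oxa-Michael cyclisation of A1. The ground against it is mechanistic: this cyclisation is reversible, and the reverse reaction is the very process that racemises C2, so an enantioselective version on an unactivated chalcone has no driving force that protects the product. It also leaves the Z side chain unsolved, since it would have to be built on the acetophenone half by prenylation and oxidation, which favours the E alcohol. The chosen plan sets C2 by an irreversible C–C bond formation and never passes through A1.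

Alternative 2: The C8–C1″ bond could be cut by a [3,3] shift. The forward key step would be an aromatic Claisen rearrangement of the tertiary allyl aryl ether A2, made from 4 and isoprene monoxide. The chair transition state places the larger of the two substituents on the oxygen-bearing carbon (CH2OH against CH3) equatorial, which leads it trans to C1″, so the E isomer or a mixture is expected. Migration to C6 and the high temperature are further liabilities. The chosen plan fixes the geometry in a ring before the C–C bond is made.

Alternative 3: The C2″=C3″ double bond could be cut. The forward key step would be a Still–Gennari olefination of the arylacetaldehyde A3 to the Z enoate A4, followed by hydride reduction. A3 is an arylacetaldehyde flanked by two oxygens and should enolise into conjugation under the basic olefination conditions. The reduction of A4 to the alcohol would also have to spare the pyranone carbonyl, which forces extra protection and redox steps. The count is about four steps for the chain (allyl transfer, oxidative cleavage, olefination, reduction) against one in the chosen plan.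

Key step: step 3

Assumption: compounds 1, 4 and 9 are taken as purchasable.

Assumption: the facial sense of the pyridine-oxazoline palladium arylation is taken to follow the usual model, in which the (S)-ligand leads to (2R)-flavanones; the (R)-ligand is therefore specified, and the antipodal ligand would be used if the sense were the reverse.

## Route

Step 1
Reactants: 1 prop-2-yn-1-ol
Product: 3 4-methyl-2,5-dihydro-1,2-oxaborol-2-ol, via cyclic alkenylmagnesium alkoxide 2 (not isolated)
Conditions: MeMgBr (2.5 equiv), CuI (10 mol%), THF, 0 °C to rt; B(OMe)3, −78 °C to rt; 1 M HCl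
Reagents that add atoms: methylmagnesium bromide, C[Mg]Br; trimethyl borate, COB(OC)OC; water, O
Why: Alkoxide-directed, CuI-catalysed anti-carbomagnesiation of the propargylic alkoxide puts CH3 on the internal carbon and magnesium on the terminal carbon, cis to CH2O in the five-membered chelate 2. Exchange of magnesium for boron occurs with retention and hydrolysis closes the oxaborole, so the Z relation of boron and CH2O is held by a ring throughout.

Step 2
Reactants: 4 7-hydroxy-4H-chromen-4-one
Product: 5 8-[(dimethylamino)methyl]-7-hydroxy-4H-chromen-4-one
Conditions: CH2(NMe2)2 (1.2 equiv), i-PrOH, 80 °C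
Reagents that add atoms: bis(dimethylamino)methane, CN(C)CN(C)C
Why: Mannich reaction (ortho-aminomethylation of a phenol): the iminium ion from the aminal is delivered by hydrogen bonding to the 7-OH and attacks C8, the more nucleophilic ortho position between O7 and O1. The phenoxide character of O7 deactivates C2 of the pyranone towards the liberated amine.

Step 3
Reactants: 5 8-[(dimethylamino)methyl]-7-hydroxy-4H-chromen-4-one; 3 4-methyl-2,5-dihydro-1,2-oxaborol-2-ol
Product: 7 7-hydroxy-8-[(2Z)-4-hydroxy-3-methylbut-2-en-1-yl]-4H-chromen-4-one, via ortho-quinone methide 6 (not isolated)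
Conditions: 3 (1.5 equiv), 4 Å molecular sieves, 1,4-dioxane–PhMe, 100–110 °C; then aq. citric acid, THF, rt
Reagents that add atoms: none
Why: Condensation of the 7-OH of 5 with the B–OH of 3 gives an aryloxyborane whose boron is chelated by the neighbouring NMe2; the boron-bound nitrogen is a leaving group, and heat expels it as a B–NMe2 unit to release ortho-quinone methide 6, still held on boron through its carbonyl oxygen. The alkenyl group then migrates from tetracoordinate boron to the exocyclic CH2 through a six-membered B–O7–C7–C8–C1″···C2″ transition state, which rearomatises ring A and forms the C1″–C2″ bond. The closest known reaction type is the conjugate addition of alkenyl- and arylboron reagents to ortho-quinone methides released from ortho-hydroxybenzyl ethers or amines, a Petasis-type boron-to-carbon transfer. No ring is closed and no stereocentre is formed; the stereochemical element is the double bond, whose Z geometry is fixed beforehand by the oxaborole ring and is carried over because migration from boron occurs with retention at the sp2 carbon. The selectivity needed is capture of 6 by the alkenyl group in preference to oligomerisation of 6, re-addition of dimethylamine and attack at C2 of the pyranone; delivery within the boron complex and retention of the amine on boron should secure it. The chain oxygen stays on boron until the aqueous work-up, so it cannot add to 6, and the work-up then frees the Z allylic alcohol. The ketone and the pyranone double bond should be untouched because no nucleophile stronger than a boronate is present.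

Step 4
Reactants: 7 7-hydroxy-8-[(2Z)-4-hydroxy-3-methylbut-2-en-1-yl]-4H-chromen-4-one
Product: 8 7-[(tert-butyldimethylsilyl)oxy]-8-[(2Z)-4-[(tert-butyldimethylsilyl)oxy]-3-methylbut-2-en-1-yl]-4H-chromen-4-one
Conditions: TBSCl (2.4 equiv), imidazole, DMF, 0 °C to rt
Reagents that add atoms: tert-butyldimethylsilyl chloride, CC(C)(C)[Si](C)(C)Cl
Why: Standard silylation of a phenol and a primary alcohol. It masks O7 and O4″ so that neither can take part in oxypalladation or allylic ionisation at cationic divalent palladium in step 7.

Step 5
Reactants: 9 4-bromobenzene-1,2-diol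
Product: 10 4-bromo-1,2-bis[(tert-butyldimethylsilyl)oxy]benzene
Conditions: TBSCl (2.3 equiv), imidazole, DMF, rt
Reagents that add atoms: tert-butyldimethylsilyl chloride, CC(C)(C)[Si](C)(C)Cl
Why: Standard double silylation of a catechol; the silyl ethers match those of 8 so that one fluoride step clears all four at the end.

Step 6
Reactants: 10 4-bromo-1,2-bis[(tert-butyldimethylsilyl)oxy]benzene
Product: 12 {3,4-bis[(tert-butyldimethylsilyl)oxy]phenyl}boronic acid, via aryllithium 11 (not isolated)
Conditions: n-BuLi, THF, −78 °C; B(Oi-Pr)3, −78 °C to rt; 1 M HCl, 0 °C
Reagents that add atoms: triisopropyl borate, CC(C)OB(OC(C)C)OC(C)C; water, O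
Why: Bromine–lithium exchange, borylation of aryllithium 11 and hydrolysis of the borate. The lithium is not ortho to a silyloxy group, so no retro-Brook silyl shift is expected.

Step 7
Reactants: 8 7-[(tert-butyldimethylsilyl)oxy]-8-[(2Z)-4-[(tert-butyldimethylsilyl)oxy]-3-methylbut-2-en-1-yl]-4H-chromen-4-one; 12 {3,4-bis[(tert-butyldimethylsilyl)oxy]phenyl}boronic acid
Product: 13 (2S)-2-{3,4-bis[(tert-butyldimethylsilyl)oxy]phenyl}-7-[(tert-butyldimethylsilyl)oxy]-8-[(2Z)-4-[(tert-butyldimethylsilyl)oxy]-3-methylbut-2-en-1-yl]-2,3-dihydro-4H-chromen-4-one
Conditions: Pd(OCOCF3)2 (5 mol%), (R)-t-BuPyOx (6 mol%), NH4PF6 (30 mol%), H2O (5 equiv), ClCH2CH2Cl, 60 °C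
Reagents that add atoms: none
Why: Enantioselective palladium-catalysed conjugate addition of an arylboronic acid to a chromone: 12 transmetalates to a cationic divalent palladium aryl carrying the pyridine-oxazoline ligand, C2=C3 of 8 inserts with aryl delivery to C2 on the face set by the tert-butyl group of the ligand, and water protonates the palladium enolate, so no flavone forms. The (R)-ligand is chosen to give (2S), and the non-basic medium should leave the new stereocentre, the silyl ethers and the trisubstituted alkene untouched.

Step 8
Reactants: 13 (2S)-2-{3,4-bis[(tert-butyldimethylsilyl)oxy]phenyl}-7-[(tert-butyldimethylsilyl)oxy]-8-[(2Z)-4-[(tert-butyldimethylsilyl)oxy]-3-methylbut-2-en-1-yl]-2,3-dihydro-4H-chromen-4-one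
Product: 14 (2S)-2-(3,4-dihydroxyphenyl)-7-hydroxy-8-[(2Z)-4-hydroxy-3-methylbut-2-en-1-yl]-2,3-dihydro-4H-chromen-4-one
Conditions: HF·pyridine, pyridine, THF, 0 °C to rt, under argon
Reagents that add atoms: none
Why: Fluoride-mediated cleavage of three aryl silyl ethers and one primary alkyl silyl ether in a pyridine-buffered, weakly acidic medium. No base strong enough for retro-oxa-Michael opening at C2 and no acid strong enough to ionise the allylic alcohol is present, so C2 and the Z alkene should be unchanged.

## Compound list

1 | prop-2-yn-1-ol | C#CCO | starting material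
2 | 4-methyl-2,5-dihydro-1,2-oxamagnesole (cyclic alkenylmagnesium alkoxide) | CC1=C[Mg]OC1 | intermediate (not isolated)
3 | 4-methyl-2,5-dihydro-1,2-oxaborol-2-ol | CC1=CB(O)OC1 | intermediate
4 | 7-hydroxy-4H-chromen-4-one | Oc1ccc2c(c1)OC=CC2=O | starting material
5 | 8-[(dimethylamino)methyl]-7-hydroxy-4H-chromen-4-one | CN(C)Cc1c(O)ccc2c1OC=CC2=O | intermediate
6 | 8-methylidene-4H-chromene-4,7(8H)-dione (ortho-quinone methide, boron-bound in the flask) | C=C1C(=O)C=CC2=C1OC=CC2=O | intermediate (not isolated)
7 | 7-hydroxy-8-[(2Z)-4-hydroxy-3-methylbut-2-en-1-yl]-4H-chromen-4-one | C/C(=C/Cc1c(O)ccc2c1OC=CC2=O)CO | intermediate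
8 | 7-[(tert-butyldimethylsilyl)oxy]-8-[(2Z)-4-[(tert-butyldimethylsilyl)oxy]-3-methylbut-2-en-1-yl]-4H-chromen-4-one | C/C(=C/Cc1c(O[Si](C)(C)C(C)(C)C)ccc2c1OC=CC2=O)CO[Si](C)(C)C(C)(C)C | intermediate
9 | 4-bromobenzene-1,2-diol | Oc1ccc(Br)cc1O | starting material
10 | 4-bromo-1,2-bis[(tert-butyldimethylsilyl)oxy]benzene | CC(C)(C)[Si](C)(C)Oc1ccc(Br)cc1O[Si](C)(C)C(C)(C)C | intermediate
11 | {3,4-bis[(tert-butyldimethylsilyl)oxy]phenyl}lithium | [Li]c1ccc(O[Si](C)(C)C(C)(C)C)c(O[Si](C)(C)C(C)(C)C)c1 | intermediate (not isolated)
12 | {3,4-bis[(tert-butyldimethylsilyl)oxy]phenyl}boronic acid | OB(O)c1ccc(O[Si](C)(C)C(C)(C)C)c(O[Si](C)(C)C(C)(C)C)c1 | intermediate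
13 | (2S)-2-{3,4-bis[(tert-butyldimethylsilyl)oxy]phenyl}-7-[(tert-butyldimethylsilyl)oxy]-8-[(2Z)-4-[(tert-butyldimethylsilyl)oxy]-3-methylbut-2-en-1-yl]-2,3-dihydro-4H-chromen-4-one | C/C(=C/Cc1c(O[Si](C)(C)C(C)(C)C)ccc2c1O[C@H](c1ccc(O[Si](C)(C)C(C)(C)C)c(O[Si](C)(C)C(C)(C)C)c1)CC2=O)CO[Si](C)(C)C(C)(C)C | intermediate
14 | (2S)-2-(3,4-dihydroxyphenyl)-7-hydroxy-8-[(2Z)-4-hydroxy-3-methylbut-2-en-1-yl]-2,3-dihydro-4H-chromen-4-one | C/C(=C/Cc1c(O)ccc2c1O[C@H](c1ccc(O)c(O)c1)CC2=O)CO | target

## Step count and least certain steps

Total: 8 steps. Longest linear sequence: 5 steps (steps 2, 3, 4, 7, 8 from compound 4; equally steps 1, 3, 4, 7, 8 from compound 1).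

**Step 3 (key step).** The release of 6 may need a temperature at which protodeboronation of 3 or oligomerisation of 6 outruns the alkenyl transfer. The freed dimethylamine may add to C2 and open the pyranone. After the transfer, the Lewis-acidic boron may promote cyclisation of O7 onto the allylic position. The fallback sets out from 5 and comes back at 7, and it replaces the quinone methide by a cross-coupling. Heating 5 in acetic anhydride should exchange the amine for acetate and acetylate O7, giving (7-acetoxy-4-oxo-4H-chromen-8-yl)methyl acetate F1. A Suzuki–Miyaura coupling of this benzylic acetate with 3 (Pd(OAc)2, DPEphos, K2CO3, toluene–water, 80 °C) should form 8-[(2Z)-4-hydroxy-3-methylbut-2-en-1-yl]-4-oxo-4H-chromen-7-yl acetate F2. It would proceed by oxidative addition of zerovalent palladium into the benzylic C–O bond, transmetalation with retention of the alkene geometry and reductive elimination. Brief methanolysis (K2CO3, MeOH, 0 °C) would remove the aryl acetate and give 7.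

**Step 7.** Facial discrimination may be poor on a chromone that carries a 7-silyloxy group and an 8-substituent. The electron-rich boronic acid may protodeboronate, and fluoride from hexafluorophosphate may cause partial loss of aryl silyl groups. The fallback sets out from 8 and 12 and comes back at 13, and it separates the construction of the C2–C1′ bond from the control of configuration. A racemic conjugate arylation (Pd(OCOCF3)2, 2,2′-bipyridine, aqueous ClCH2CH2Cl, 60 °C) should give rac-2-{3,4-bis[(tert-butyldimethylsilyl)oxy]phenyl}-7-[(tert-butyldimethylsilyl)oxy]-8-[(2Z)-4-[(tert-butyldimethylsilyl)oxy]-3-methylbut-2-en-1-yl]-2,3-dihydro-4H-chromen-4-one F3. A kinetic resolution by asymmetric transfer hydrogenation would follow (RuCl(p-cymene)(TsDPEN) in the antipode that reduces the (2R)-ketone, HCO2H–Et3N, rt). It should convert the unwanted enantiomer into (2R,4R)-2-{3,4-bis[(tert-butyldimethylsilyl)oxy]phenyl}-7-[(tert-butyldimethylsilyl)oxy]-8-[(2Z)-4-[(tert-butyldimethylsilyl)oxy]-3-methylbut-2-en-1-yl]-3,4-dihydro-2H-chromen-4-ol F4 and leave the (2S)-ketone 13, which is separated by chromatography.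

**Step 2.** Aminomethylation may occur at C6 as well as C8, or twice, and the liberated dimethylamine may add to C2 with opening of the pyranone. The fallback sets out from 4 and comes back at 5, and it brings in the carbon and the nitrogen separately under acidic conditions. A Duff formylation (hexamethylenetetramine, CF3CO2H, 80 °C; aq. HCl) should give 7-hydroxy-4-oxo-4H-chromene-8-carbaldehyde F5, with the aldehyde directed to C8 by the 7-OH. Reductive amination (Me2NH·HCl, NaBH(OAc)3, ClCH2CH2Cl, rt) would give 5.

**Step 1.** The chelated alkenylmagnesium alkoxide 2 may exchange slowly with the borate, excess MeMgBr may consume the borate, and the small, water-soluble 3 may be lost on isolation. The fallback sets out from 1 and comes back at 3, and it isolates the geometry as a vinyl iodide before boron is introduced. The same carbomagnesiation quenched with I2 should give (2Z)-3-iodo-2-methylprop-2-en-1-ol F6. A Miyaura borylation (B2pin2, PdCl2(dppf), KOAc, 1,4-dioxane, 60 °C) should give (2Z)-2-methyl-3-(4,4,5,5-tetramethyl-1,3,2-dioxaborolan-2-yl)prop-2-en-1-ol F7. Oxidative removal of the pinacol (NaIO4, NH4OAc, acetone–water) would close the ring to 3.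

## Further compounds

F1 | step 3 | (7-acetoxy-4-oxo-4H-chromen-8-yl)methyl acetate | CC(=O)OCc1c(OC(C)=O)ccc2c1OC=CC2=O
F2 | step 3 | 8-[(2Z)-4-hydroxy-3-methylbut-2-en-1-yl]-4-oxo-4H-chromen-7-yl acetate | C/C(=C/Cc1c(OC(C)=O)ccc2c1OC=CC2=O)CO
F3 | step 7 | rac-2-{3,4-bis[(tert-butyldimethylsilyl)oxy]phenyl}-7-[(tert-butyldimethylsilyl)oxy]-8-[(2Z)-4-[(tert-butyldimethylsilyl)oxy]-3-methylbut-2-en-1-yl]-2,3-dihydro-4H-chromen-4-one | C/C(=C/Cc1c(O[Si](C)(C)C(C)(C)C)ccc2c1OC(c1ccc(O[Si](C)(C)C(C)(C)C)c(O[Si](C)(C)C(C)(C)C)c1)CC2=O)CO[Si](C)(C)C(C)(C)C
F4 | step 7 | (2R,4R)-2-{3,4-bis[(tert-butyldimethylsilyl)oxy]phenyl}-7-[(tert-butyldimethylsilyl)oxy]-8-[(2Z)-4-[(tert-butyldimethylsilyl)oxy]-3-methylbut-2-en-1-yl]-3,4-dihydro-2H-chromen-4-ol | C/C(=C/Cc1c(O[Si](C)(C)C(C)(C)C)ccc2c1O[C@@H](c1ccc(O[Si](C)(C)C(C)(C)C)c(O[Si](C)(C)C(C)(C)C)c1)C[C@H]2O)CO[Si](C)(C)C(C)(C)C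
F5 | step 2 | 7-hydroxy-4-oxo-4H-chromene-8-carbaldehyde | O=Cc1c(O)ccc2c1OC=CC2=O
F6 | step 1 | (2Z)-3-iodo-2-methylprop-2-en-1-ol | C/C(=C/I)CO
F7 | step 1 | (2Z)-2-methyl-3-(4,4,5,5-tetramethyl-1,3,2-dioxaborolan-2-yl)prop-2-en-1-ol | C/C(=C/B1OC(C)(C)C(C)(C)O1)CO
A1 | alternative 1 | (2E)-1-{2,4-dihydroxy-3-[(2Z)-4-hydroxy-3-methylbut-2-en-1-yl]phenyl}-3-(3,4-dihydroxyphenyl)prop-2-en-1-one | C/C(=C/Cc1c(O)ccc(C(=O)/C=C/c2ccc(O)c(O)c2)c1O)CO
A2 | alternative 2 | rac-7-[(1-hydroxy-2-methylbut-3-en-2-yl)oxy]-4H-chromen-4-one | C=CC(C)(CO)Oc1ccc2c(c1)OC=CC2=O
A3 | alternative 3 | 2-{7-[(tert-butyldimethylsilyl)oxy]-4-oxo-4H-chromen-8-yl}acetaldehyde | O=CCc1c(O[Si](C)(C)C(C)(C)C)ccc2c1OC=CC2=O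
A4 | alternative 3 | methyl (2Z)-4-{7-[(tert-butyldimethylsilyl)oxy]-4-oxo-4H-chromen-8-yl}-2-methylbut-2-enoate | COC(=O)/C(C)=C\Cc1c(O[Si](C)(C)C(C)(C)C)ccc2c1OC=CC2=O
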